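All runs were computed on assumed constants, noise included.

In a one-step world, electrophile lost and product made would be the same number, so the examination opens by asking how far this flask departs from that world.

| flask | electrophile | nucleophile | buffer base | buffer acid | scavenger | remark | time |
|---|---|---|---|---|---|---|---|
| teal | 0.020 M | 0.036 M | 0.020 M | 2 mM | 10 mM | the very flask that is asked about, followed so far |  |
| flask | 0.020 M | 0.0360 M | 0.0200 M | 2.00 mM | 10.0 mM |  | 4.0 h |

teal run (percent of the electrophile charged)

| time / min | electrophile / % | product / % |
|---|---|---|
| 15.0 | 90 | 2 |
| 40.0 | 81 | 12 |
| 80.0 | 67 | 18 |
| 120 | 63 | 23 |

(readings scatter by 2 percentage points)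

1. part of the electrophile that has reacted at 4.0 h
2. pH of the solution at 4.0 h

- acid is the free proton; pH is minus the decimal logarithm of its molar concentration
- what is said of leaving group includes idle adduct
- the analysis behind the earlier runs scatters by 2 percentage points, standard deviation
- on the list of suspects stand: electrophile + nucleophile -> acid + product + leaving group; protonated nucleophile <-> nucleophile + acid; buffer acid <-> buffer base + acid; electrophile + leaving group <-> idle adduct; scavenger + leaving group -> scavenged by-product
- what has gone from electrophile into another species counts as reacted, even if it can come back
- the earlier runs do not show the pH; that part of a forecast is a guess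

*What is the gap at the last reading?* At 120 min the electrophile stands at 63% and the product at 23%, so 14.0% of the charge is neither. I call this the parked share, the charge that has left the electrophile without becoming product.

*Is that more than noise?* Two readings, each scattering by 2 percentage points, give a difference good to about 2.8 points, so I take the gap as real. It counts as reacted, and the idle adduct is the suspect that can hold it.

*And the product at 4.0 h?* The nucleophile is charged at 1.80 equivalents, so I treat it as constant, which makes the step pseudo-first-order. Each stretch of 120 min then leaves the same fraction, 77.0%, not yet turned into product. That gives 40.7% product.

*Isn't that excess weak?* Yes, so I expect this figure to run high. The small term is held fixed, and my reckoning is 54.7% reacted.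

*And the pH?* The readings do not show it and no buffer constant is given, so I offer no number.

The forecast says 48% reacted and pH 7.5, with the grounds that “adduct should stay near 12%, possibly declining”. It differs from my 54.7%.

The flask gives 54.1% reacted and pH 9.88.

    electrophile + nucleophile → acid + product + leaving group (k = 0.0890 L mol⁻¹ min⁻¹)
    protonated nucleophile ⇌ nucleophile + acid, settled at all times (K = 3.20 × 10⁻¹⁰ M)
    buffer acid ⇌ buffer base + acid, settled at all times (K = 3.20 × 10⁻⁹ M)
    electrophile + leaving group ⇌ idle adduct, settled at all times (K = 3600 L mol⁻¹)
    scavenger + leaving group → scavenged by-product (k = 26.0 L mol⁻¹ min⁻¹)

At 4.0 h the flask holds 36.2% product and 17.9% idle adduct, so my product ran high and the parked share of 14.0% ran low, and the nearness of my total is no check. Of the leaving group released with that product, the flask then holds 17.7% of the electrophile charge as scavenged by-product, about as much as in the idle adduct, and 1.08 × 10⁻⁴ M free.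

For the neighbour read at 6.0 h, the same reckoning gives 54.3% product plus 14.0%, which is 68.3%. That neighbour gives 61.3%, with 44.6% product, 16.6% idle adduct and 48% of its nucleophile left.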